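Ring C of the lower (epigallocatechin) unit is cut at C4–C4a and C2–C3. After the robinetinidol unit has been joined to C8 of a phloroglucinol ring through a silicon tether from its O3 (which sets the 4β bond), the free O1 carries the ring B aldehyde as an O-aryl acylal. One operation then ionises it to the O-aryl oxocarbenium ion (C4a=C8a–O1=C2) and annulates a two-carbon enediol disilyl ether across C2 and C4a, giving the flavan-3-one. The step exploits the 1,2-dioxygenated C2–C3 edge and the fact that C4a is the only free carbon ortho to O1. C2 and C3 are then set together by a dynamic kinetic hydrogenation.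

Key step: step 9

Remark: (+)-(2R,3R)-dihydrorobinetin is taken as a purchasable chiral-pool flavanonol; the double-bond geometry of the enediol disilyl ether is taken to be irrelevant because both isomers converge on the same ketone.

Step 1
Reactants: 1 (+)-dihydrorobinetin
Product: 2 tetra-O-benzyl-dihydrorobinetin: (2R,3R)-7-benzyloxy-3-hydroxy-2-[3,4,5-tris(benzyloxy)phenyl]chroman-4-one
Conditions: BnBr (4.4 equiv), K2CO3, DMF, rt
Reagents that add atoms: benzyl bromide BrCc1ccccc1
Why: Williamson etherification in which K2CO3 deprotonates only the four phenols, so the secondary C3 hydroxyl stays free and no stereocenter is touched.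

Step 2
Reactants: 2 tetra-O-benzyl-dihydrorobinetin
Product: 4 (2R,3S)-7-benzyloxy-4-methoxy-2-[3,4,5-tris(benzyloxy)phenyl]chroman-3-ol (both C4 epimers), via flavan-3,4-diol 3 (not isolated)
Conditions: NaBH4, THF–MeOH, 0 °C; then PPTS to pH 3–4, MeOH, rt
Reagents that add atoms: methanol CO
Why: Hydride reduction of the aryl ketone followed by acid-catalysed SN1 etherification of the benzylic C4 hydroxyl (para to the 7-benzyloxy group) by the solvent; C2 and C3 are untouched and the C4 configuration is immaterial because C4 is ionised again in step 4.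

Step 3
Reactants: 4 the 4-methoxyflavan-3-ol; 5 3,5-bis(benzyloxy)phenol
Product: 7 mixed silaketal in which O3 of 4 and the oxygen of 5 are joined by Si(i-Pr)2, via chlorosilyl ether 6 (not isolated)
Conditions: i-Pr2SiCl2 (3 equiv), imidazole, CH2Cl2, 0 °C; excess silane removed in vacuo; then 5, imidazole, DMAP (cat.), DMF, rt
Reagents that add atoms: dichlorodi(propan-2-yl)silane CC(C)[Si](Cl)(Cl)C(C)C
Why: Stepwise silyl ether formation at a dichlorosilane (temporary silicon tether), the hindered secondary hydroxyl taking one chloride from excess silane and the phenol the second; no stereocenter is touched.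

Step 4
Reactants: 7 mixed silaketal
Product: 8 cis-fused cyclic silyl ether: (2R,3S,4R)-7-benzyloxy-2-[3,4,5-tris(benzyloxy)phenyl]chroman whose C4 carries (β) C1 of a 4,6-bis(benzyloxy)-2-oxyphenyl ring and whose O3 and that ring oxygen are bridged by Si(i-Pr)2
Conditions: TMSOTf (0.2 equiv), 4 Å molecular sieves, CH2Cl2 (0.002 M), −78 to −40 °C; Et3N quench
Reagents that add atoms: none
Why: Intramolecular Friedel–Crafts alkylation in which TMSOTf ionises the C4 methyl ether to the para-alkoxy benzylic cation and the ring carbon ortho to the silylated phenol oxygen, held by the O3–Si–O tether, can reach the empty orbital only from the face of O3, so the seven-membered ring closes 3,4-cis and C4 is set as 4β (R); the two ortho carbons of the symmetric phenol are equivalent, so one constitution results.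

Step 5
Reactants: 8 cyclic silyl ether
Product: 9 (2R,3S,4R)-7-benzyloxy-4-[2,4-bis(benzyloxy)-6-hydroxyphenyl]-3-[diisopropyl(methyl)silyloxy]-2-[3,4,5-tris(benzyloxy)phenyl]chroman
Conditions: MeLi (1.1 equiv), THF, −78 °C; sat. aq. NH4Cl
Reagents that add atoms: methyllithium [Li]C
Why: Nucleophilic substitution at silicon in which methyllithium expels the better leaving group, the phenoxide, so that O1 of the future lower unit is freed while O3 of the upper unit stays protected as a trialkylsilyl ether; no stereocenter is touched.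

Step 6
Reactants: 10 3,4,5-tris(benzyloxy)benzaldehyde
Product: 11 chloro[3,4,5-tris(benzyloxy)phenyl]methyl pivalate (racemic)
Conditions: pivaloyl chloride (1.2 equiv), ZnCl2 (5 mol%), CH2Cl2, 0 °C to rt; used crude
Reagents that add atoms: pivaloyl chloride CC(C)(C)C(Cl)=O
Why: Lewis-acid-catalysed addition of an acyl chloride across the aldehyde C=O (formation of an alpha-chloroalkyl ester), a standard entry to acyloxyalkyl halides; the new center is racemic and is planarised later.

Step 7
Reactants: 9 phenol; 11 alpha-chloroalkyl pivalate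
Product: 12 O-aryl acylal in which the phenol oxygen of 9 is bonded to CH[3,4,5-tris(benzyloxy)phenyl](OCO-t-Bu) (both epimers at the acetal carbon)
Conditions: Cs2CO3, DMF, 0 °C
Reagents that add atoms: none
Why: Williamson-type O-alkylation of the caesium phenoxide by the alpha-chloroalkyl ester (as in the making of acyloxymethyl ethers of phenols), the bulky pivaloyl group suppressing acyl transfer; the acetal carbon is formed as both epimers, which is of no consequence.

Step 8
Reactants: 13 glycolaldehyde dimer (1,4-dioxane-2,5-diol)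
Product: 14 1,2-bis(trimethylsilyloxy)ethene (mainly Z)
Conditions: TMSCl, Et3N, DMF, 80 °C; distillation
Reagents that add atoms: chlorotrimethylsilane C[Si](C)(C)Cl
Why: Thermal cracking of the dimer, O-silylation and classical silyl enol ether formation from the aldehyde (TMSCl, Et3N, DMF); the geometry of the double bond does not matter.

Step 9
Reactants: 12 O-aryl acylal; 14 1,2-bis(trimethylsilyloxy)ethene
Product: 17 flavan-3-one: 5,7-bis(benzyloxy)-2-[3,4,5-tris(benzyloxy)phenyl]chroman-3-one carrying at C8 the (2R,3S,4R)-7-benzyloxy-3-[diisopropyl(methyl)silyloxy]-2-[3,4,5-tris(benzyloxy)phenyl]chroman-4-yl group (both C2 epimers of the new ring), via silyloxy aldehyde 15 (not isolated), via bis-silyloxy flavan 16 (not isolated)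
Conditions: 14 (1.5 equiv), TMSOTf (1.0 equiv), CH2Cl2 (0.01 M), −78 °C, then warm to 0 °C; aq. NaHCO3
Reagents that add atoms: none
Why: Proposed new method: TMSOTf silylates the pivalate carbonyl and expels it, so that 12 ionises to the O-aryl oxocarbenium ion (pivalate is the better leaving group and the aryloxy group stays on C2); 14 then adds through carbon in a Mukaiyama-type step (C2–C3), which uncovers C4 as a silyl-activated aldehyde that alkylates C4a (C4–C4a), and ionisation of the benzylic C4 silyl ether followed by a 1,2-hydride shift from C3 (semipinacol) or by loss of H3 and hydrolysis gives the C3 ketone. The closest known reactions are the oxa-Povarov annulation of aryl oxocarbenium ions with alkenes and the Lewis-acid addition of enol silanes to alpha-acyloxy ethers; the new element is an enediol disilyl ether as the two-carbon partner that ends as CH2–C(=O). Ring C of the lower unit closes by a 6-exo-trig Friedel–Crafts attack of C4a on the C4 carbonyl, so that the whole is a formal [4+2] annulation of the C4a=C8a–O1=C2 unit with C3=C4. C2 is formed without control on purpose, because it is alpha to the new ketone and is set together with C3 in step 10, and the transient centers at C3 and C4 disappear. The step needs chemoselective ionisation (secured by the acylal), oxygen at C3 and not at C4 (the carbon that bonds to C2 keeps its silyloxy group and only the benzylic C4 oxygen can ionise, while the symmetric reagent has no regiochemistry of its own), closure at C4a (the only free carbon ortho to O1, since C8 carries the upper unit), and capture of the cations by 14 and by the internal hydride before ring carbons of a second molecule intervene (the enol silane is the stronger nucleophile and the solution is dilute).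

Step 10
Reactants: 17 flavan-3-one
Product: 18 (2R,3R)-2,3-cis alcohol: 5,7-bis(benzyloxy)-2-[3,4,5-tris(benzyloxy)phenyl]chroman-3-ol carrying at C8 the same silyl-protected upper flavanyl group
Conditions: RuCl2(Xyl-SDP)(DPEN) (2 mol%, matched diphosphine–diamine pair), KOt-Bu (0.3 equiv), H2 (50 atm), i-PrOH–toluene, rt
Reagents that add atoms: none
Why: Asymmetric ketone hydrogenation with dynamic kinetic resolution (Noyori type, as established for alpha-aryl and alpha-aryloxy ketones), in which the base epimerises C2 (alpha to the ketone, benzylic and oxygen-bearing) faster than reduction, the catalyst enantiomer matched to the 2R epimer is used, and hydride adds to the carbonyl face anti to the C2 aryl group, which gives the 2,3-cis (2R,3R) alcohol.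

Step 11
Reactants: 18 (2R,3R)-alcohol; 19 3,4,5-tris(benzyloxy)benzoic acid
Product: 20 3-O-[3,4,5-tris(benzyloxy)benzoyl] ester of 18
Conditions: DCC, DMAP, CH2Cl2, rt
Reagents that add atoms: none
Why: Steglich esterification of the only free hydroxyl (the upper O3 is still silylated), with retention at C3.

Step 12
Reactants: 20 silyl-protected ester
Product: 21 dodeca-O-benzyl robinetinidol-(4β→8)-epigallocatechin 3-O-gallate
Conditions: HF·pyridine, THF–pyridine, 0 °C to rt
Reagents that add atoms: none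
Why: Fluoride-mediated cleavage of the trialkylsilyl ether under conditions that leave the aryl ester and benzyl ethers intact; no stereocenter is touched.

Step 13
Reactants: 21 dodeca-O-benzyl ether
Product: 22 robinetinidol-(4β→8)-epigallocatechin 3-O-gallate (target)
Conditions: H2 (1 atm), Pd(OH)2/C, THF–MeOH, rt
Reagents that add atoms: none
Why: Catalytic hydrogenolysis of the twelve benzyl ethers, under which the gallate ester and the diarylmethine interflavan bond persist and no stereocenter is touched.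

Compound list
1 | (+)-dihydrorobinetin, (2R,3R)-3,7-dihydroxy-2-(3,4,5-trihydroxyphenyl)chroman-4-one | O=C1c2ccc(O)cc2O[C@H](c2cc(O)c(O)c(O)c2)[C@H]1O | starting material
2 | (2R,3R)-7-benzyloxy-3-hydroxy-2-[3,4,5-tris(benzyloxy)phenyl]chroman-4-one | O=C1c2ccc(OCc3ccccc3)cc2O[C@H](c2cc(OCc3ccccc3)c(OCc3ccccc3)c(OCc3ccccc3)c2)[C@H]1O | intermediate
3 | (2R,3S,4R)-7-benzyloxy-2-[3,4,5-tris(benzyloxy)phenyl]chroman-3,4-diol (not isolated) | O[C@@H]1c2ccc(OCc3ccccc3)cc2O[C@H](c2cc(OCc3ccccc3)c(OCc3ccccc3)c(OCc3ccccc3)c2)[C@H]1O | intermediate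
4 | (2R,3S)-7-benzyloxy-4-methoxy-2-[3,4,5-tris(benzyloxy)phenyl]chroman-3-ol (both C4 epimers) | COC1c2ccc(OCc3ccccc3)cc2O[C@H](c2cc(OCc3ccccc3)c(OCc3ccccc3)c(OCc3ccccc3)c2)[C@H]1O | intermediate
5 | 3,5-bis(benzyloxy)phenol | Oc1cc(OCc2ccccc2)cc(OCc2ccccc2)c1 | starting material
6 | 3-O-[chloro(diisopropyl)silyl] ether of 4 (not isolated) | COC1c2ccc(OCc3ccccc3)cc2O[C@H](c2cc(OCc3ccccc3)c(OCc3ccccc3)c(OCc3ccccc3)c2)[C@H]1O[Si](Cl)(C(C)C)C(C)C | intermediate
7 | mixed silaketal: 3-O-{[3,5-bis(benzyloxy)phenoxy]diisopropylsilyl} ether of 4 | COC1c2ccc(OCc3ccccc3)cc2O[C@H](c2cc(OCc3ccccc3)c(OCc3ccccc3)c(OCc3ccccc3)c2)[C@H]1O[Si](C(C)C)(C(C)C)Oc1cc(OCc2ccccc2)cc(OCc2ccccc2)c1 | intermediate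
8 | cis-fused cyclic silyl ether (4β-aryl, O3 and the phenol oxygen bridged by Si(i-Pr)2, seven-membered ring), upper unit (2R,3S,4R) | CC(C)[Si]1(C(C)C)Oc2cc(OCc3ccccc3)cc(OCc3ccccc3)c2[C@H]2c3ccc(OCc4ccccc4)cc3O[C@H](c3cc(OCc4ccccc4)c(OCc4ccccc4)c(OCc4ccccc4)c3)[C@H]2O1 | intermediate
9 | (2R,3S,4R)-7-benzyloxy-4-[2,4-bis(benzyloxy)-6-hydroxyphenyl]-3-[diisopropyl(methyl)silyloxy]-2-[3,4,5-tris(benzyloxy)phenyl]chroman | Oc1cc(OCc2ccccc2)cc(OCc2ccccc2)c1[C@H]1c2ccc(OCc3ccccc3)cc2O[C@H](c2cc(OCc3ccccc3)c(OCc3ccccc3)c(OCc3ccccc3)c2)[C@H]1O[Si](C)(C(C)C)C(C)C | intermediate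
10 | 3,4,5-tris(benzyloxy)benzaldehyde | O=Cc1cc(OCc2ccccc2)c(OCc2ccccc2)c(OCc2ccccc2)c1 | starting material
11 | chloro[3,4,5-tris(benzyloxy)phenyl]methyl pivalate (racemic) | CC(C)(C)C(=O)OC(Cl)c1cc(OCc2ccccc2)c(OCc2ccccc2)c(OCc2ccccc2)c1 | intermediate
12 | O-aryl acylal: phenol oxygen of 9 bonded to CH[3,4,5-tris(benzyloxy)phenyl](pivaloyloxy), both epimers at the acetal carbon | CC(C)(C)C(=O)OC(c1cc(OCc2ccccc2)c(OCc2ccccc2)c(OCc2ccccc2)c1)Oc1cc(OCc2ccccc2)cc(OCc2ccccc2)c1[C@H]1c2ccc(OCc3ccccc3)cc2O[C@H](c2cc(OCc3ccccc3)c(OCc3ccccc3)c(OCc3ccccc3)c2)[C@H]1O[Si](C)(C(C)C)C(C)C | intermediate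
13 | glycolaldehyde dimer (1,4-dioxane-2,5-diol) | OC1COC(O)CO1 | starting material
14 | (Z)-1,2-bis(trimethylsilyloxy)ethene | C[Si](C)(C)O/C=C\O[Si](C)(C)C | intermediate
15 | 3-aryloxy-3-[3,4,5-tris(benzyloxy)phenyl]-2-(trimethylsilyloxy)propanal, aryl = the phenol ring of 9 (not isolated, stereoisomer mixture at the two new centers) | O=CC(O[Si](C)(C)C)C(c1cc(OCc2ccccc2)c(OCc2ccccc2)c(OCc2ccccc2)c1)Oc1cc(OCc2ccccc2)cc(OCc2ccccc2)c1[C@H]1c2ccc(OCc3ccccc3)cc2O[C@H](c2cc(OCc3ccccc3)c(OCc3ccccc3)c(OCc3ccccc3)c2)[C@H]1O[Si](C)(C(C)C)C(C)C | intermediate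
16 | 3,4-bis(trimethylsilyloxy)flavan of the lower unit, 8-linked to the upper unit (not isolated, stereoisomer mixture at C2, C3 and C4 of the new ring) | C[Si](C)(C)OC1C(O[Si](C)(C)C)c2c(OCc3ccccc3)cc(OCc3ccccc3)c([C@H]3c4ccc(OCc5ccccc5)cc4O[C@H](c4cc(OCc5ccccc5)c(OCc5ccccc5)c(OCc5ccccc5)c4)[C@H]3O[Si](C)(C(C)C)C(C)C)c2OC1c1cc(OCc2ccccc2)c(OCc2ccccc2)c(OCc2ccccc2)c1 | intermediate
17 | flavan-3-one of the lower unit, 8-linked to the silyl-protected upper unit (both C2 epimers of the new ring) | O=C1Cc2c(OCc3ccccc3)cc(OCc3ccccc3)c([C@H]3c4ccc(OCc5ccccc5)cc4O[C@H](c4cc(OCc5ccccc5)c(OCc5ccccc5)c(OCc5ccccc5)c4)[C@H]3O[Si](C)(C(C)C)C(C)C)c2OC1c1cc(OCc2ccccc2)c(OCc2ccccc2)c(OCc2ccccc2)c1 | intermediate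
18 | (2R,3R)-2,3-cis-flavan-3-ol of the lower unit, 8-linked to the silyl-protected upper unit | O[C@@H]1Cc2c(OCc3ccccc3)cc(OCc3ccccc3)c([C@H]3c4ccc(OCc5ccccc5)cc4O[C@H](c4cc(OCc5ccccc5)c(OCc5ccccc5)c(OCc5ccccc5)c4)[C@H]3O[Si](C)(C(C)C)C(C)C)c2O[C@@H]1c1cc(OCc2ccccc2)c(OCc2ccccc2)c(OCc2ccccc2)c1 | intermediate
19 | 3,4,5-tris(benzyloxy)benzoic acid | O=C(O)c1cc(OCc2ccccc2)c(OCc2ccccc2)c(OCc2ccccc2)c1 | starting material
20 | 3-O-[3,4,5-tris(benzyloxy)benzoyl] ester of 18 | O=C(O[C@@H]1Cc2c(OCc3ccccc3)cc(OCc3ccccc3)c([C@H]3c4ccc(OCc5ccccc5)cc4O[C@H](c4cc(OCc5ccccc5)c(OCc5ccccc5)c(OCc5ccccc5)c4)[C@H]3O[Si](C)(C(C)C)C(C)C)c2O[C@@H]1c1cc(OCc2ccccc2)c(OCc2ccccc2)c(OCc2ccccc2)c1)c1cc(OCc2ccccc2)c(OCc2ccccc2)c(OCc2ccccc2)c1 | intermediate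
21 | dodeca-O-benzyl robinetinidol-(4β→8)-epigallocatechin 3-O-gallate | O=C(O[C@@H]1Cc2c(OCc3ccccc3)cc(OCc3ccccc3)c([C@H]3c4ccc(OCc5ccccc5)cc4O[C@H](c4cc(OCc5ccccc5)c(OCc5ccccc5)c(OCc5ccccc5)c4)[C@H]3O)c2O[C@@H]1c1cc(OCc2ccccc2)c(OCc2ccccc2)c(OCc2ccccc2)c1)c1cc(OCc2ccccc2)c(OCc2ccccc2)c(OCc2ccccc2)c1 | intermediate
22 | robinetinidol-(4β→8)-epigallocatechin 3-O-gallate (CNP0269431.2) | O=C(O[C@@H]1Cc2c(O)cc(O)c([C@H]3c4ccc(O)cc4O[C@H](c4cc(O)c(O)c(O)c4)[C@H]3O)c2O[C@@H]1c1cc(O)c(O)c(O)c1)c1cc(O)c(O)c(O)c1 | target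

Total step count: 13. Longest linear sequence: 11 steps (1, 2, 3, 4, 5, 7, 9, 10, 11, 12, 13).

Steps most likely to fail

Step 9 (proposed new method). The aryl oxocarbenium ion or the later C4 benzylic cation may be captured by ring carbons of a second molecule (oligomerisation), or the benzylidene unit may migrate from O1 to carbon, before addition, ring closure and hydride shift can occur. The fallback uses known chemistry and sets out from 9 and 10. Addition of HC≡CMgBr to 10 gives 1-[3,4,5-tris(benzyloxy)phenyl]prop-2-yn-1-ol F1. Mitsunobu etherification of phenol 9 with F1 (PPh3, DIAD, THF) gives the aryl propargyl ether F2. Oxidative gold catalysis (Ph3PAuNTf2, 8-methylquinoline N-oxide, CH2Cl2, rt) converts the terminal alkyne into an alpha-oxo gold carbene that closes onto C4a, which gives ketone 17, where the route is rejoined. In this fallback C2–C3 comes with the propargyl unit and the ring closure forms only C4–C4a.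

Step 4. The seven-membered closure may be outrun by intermolecular arylation, or the Lewis acid may cleave the Si–O(aryl) bond, so that facial and ortho control are lost. The fallback sets out from 4 and 5 and replaces the silicon tether by a diester tether, a known type of intramolecular flavan-4-yl cation arylation. Phenol 5 and excess adipic acid (DCC, DMAP) give the mono-aryl adipate F3. Esterification of F3 with the C3 hydroxyl of 4 (DCC, DMAP) gives the tethered diester F4. TMSOTf at high dilution should close the twelve-membered 3,4-cis macrodiolide F5. LiOH (THF–MeOH–H2O) removes the tether to give the phenol-alcohol F6, and i-Pr2Si(OTf)2 with 2,6-lutidine bridges its two hydroxyls to give 8, where the route is rejoined.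

Step 10. The catalyst may be mismatched with the chiral substrate, or C2 may epimerise too slowly, so that the resolution is incomplete and the wrong 2,3-cis diastereomer forms. The fallback sets out from 17 and relies on substrate control and separation. LiBH(s-Bu)3 (THF, −78 °C) should reduce both C2 epimers anti to the aryl group, which gives 18 and its (2S,3S) epimer F7. The two are diastereomers because of the upper unit and are separated by chromatography, and the route is rejoined at 18. F7 is returned to 17 by Dess–Martin oxidation and base epimerisation.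

Further compounds
F1 | step 9 | 1-[3,4,5-tris(benzyloxy)phenyl]prop-2-yn-1-ol | C#CC(O)c1cc(OCc2ccccc2)c(OCc2ccccc2)c(OCc2ccccc2)c1
F2 | step 9 | aryl propargyl ether of 9 (O1 bonded to CH(C≡CH)[3,4,5-tris(benzyloxy)phenyl]) | C#CC(c1cc(OCc2ccccc2)c(OCc2ccccc2)c(OCc2ccccc2)c1)Oc1cc(OCc2ccccc2)cc(OCc2ccccc2)c1[C@H]1c2ccc(OCc3ccccc3)cc2O[C@H](c2cc(OCc3ccccc3)c(OCc3ccccc3)c(OCc3ccccc3)c2)[C@H]1O[Si](C)(C(C)C)C(C)C
F3 | step 4 | 6-[3,5-bis(benzyloxy)phenoxy]-6-oxohexanoic acid | OC(=O)CCCCC(=O)Oc1cc(OCc2ccccc2)cc(OCc2ccccc2)c1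
F4 | step 4 | mixed adipate diester of 4 (O3) and 5 | COC1c2ccc(OCc3ccccc3)cc2O[C@H](c2cc(OCc3ccccc3)c(OCc3ccccc3)c(OCc3ccccc3)c2)[C@H]1OC(=O)CCCCC(=O)Oc1cc(OCc2ccccc2)cc(OCc2ccccc2)c1
F5 | step 4 | twelve-membered cis-fused macrodiolide (4β-aryl, adipate bridging O3 and the phenol oxygen) | O=C1CCCCC(=O)Oc2cc(OCc3ccccc3)cc(OCc3ccccc3)c2[C@H]2c3ccc(OCc4ccccc4)cc3O[C@H](c3cc(OCc4ccccc4)c(OCc4ccccc4)c(OCc4ccccc4)c3)[C@H]2O1
F6 | step 4 | (2R,3S,4R)-7-benzyloxy-4-[2,4-bis(benzyloxy)-6-hydroxyphenyl]-2-[3,4,5-tris(benzyloxy)phenyl]chroman-3-ol | Oc1cc(OCc2ccccc2)cc(OCc2ccccc2)c1[C@H]1c2ccc(OCc3ccccc3)cc2O[C@H](c2cc(OCc3ccccc3)c(OCc3ccccc3)c(OCc3ccccc3)c2)[C@H]1O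
F7 | step 10 | (2S,3S)-epimer of 18 in the lower unit | O[C@H]1Cc2c(OCc3ccccc3)cc(OCc3ccccc3)c([C@H]3c4ccc(OCc5ccccc5)cc4O[C@H](c4cc(OCc5ccccc5)c(OCc5ccccc5)c(OCc5ccccc5)c4)[C@H]3O[Si](C)(C(C)C)C(C)C)c2O[C@H]1c1cc(OCc2ccccc2)c(OCc2ccccc2)c(OCc2ccccc2)c1
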